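Locants used throughout: flavan numbering (O1, C2–C4, C4a, C5–C8, C8a) for rings A and C, C1'–C6' for ring D, Cα for the alkene carbon on C8 and Cβ for the one on C1'. Compounds 1–15 are those of the steps below.

## The problem

Compound 15 is an (E)-stilbene whose alkene carbons both sit on fully flanked aromatic positions. Cα is on C8 of a 5,7-dimethoxyflavan, between O1 and 7-OMe, and Cβ is on C1' of ring D, between the C2' hydroxyl and 6'-OMe. Ring A is substituted at every carbon but C6 and ring D at every carbon but C3', so both rings need regiocontrol that electrophilic substitution alone does not guarantee (C6 against C8 on ring A). The alkene is tetra-ortho-substituted, which makes a late cross-coupling or olefination at Cα=Cβ sterically demanding. The only stereocenter is C2 (S), a benzylic ether carbon of ring C. Nothing else in the molecule can set it and it controls nothing else, so it must be introduced early and kept away from ionising acid and strong base. The 2'-hydroxystilbene is sensitive: protonation at Cβ gives a Cα cation stabilised by O1, 7-OMe and 5-OMe, which the phenol oxygen captures, and the alkene can also isomerise in light or oxidise. That weakness is the enabling feature: O2' is ortho to the alkene and Cα is on the trioxygenated ring A, so 15 is the ring-opened form of the 2-aryl-2,3-dihydrobenzofuran 13, whose O2'–Cα bond is a phenylogous acetal. Ring D without the alkene is the mirror-symmetric phenol 12, with two equivalent free ortho carbons and a blocked para carbon.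

## Retrosynthesis

**15 ⇒ 13 (through 14).** No skeletal bond is cut; O2' is reconnected to Cα, turning the alkene into the dihydrofuran of 13. This replaces the construction of a tetra-ortho-substituted alkene between two hindered arenes (the neighbouring Heck or olefination cut) by bond formation at an sp3 carbon. The forward reaction must ionise O2'–Cα but not O1–C2, cap the released phenoxide so it cannot re-add (silyl ether 14), and lose a Cβ proton to give the E-alkene.

**13 ⇒ 9 + 12.** C1'–Cβ and O2'–Cα are cut together, an oxidative (3+2) disconnection. It splits the molecule into a symmetric C9 phenol 12 and the 8-vinylflavan 9, which carries the stereocenter. The neighbouring cut at C8–Cα would need a 2-functionalised dihydrobenzofuran and a C8 nucleophile; this one uses the unfunctionalised ortho C–H of 12. The forward reaction needs two-electron oxidation, carbon bonding at Cβ and oxygen at Cα, and restraint against homocoupling and over-oxidation.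

**12 ⇒ 10 (through 11).** The C–O bond of the phenol is cut back to the only C–H of 2,6-dimethoxytoluene 10 that has no ortho substituent. Sterically governed C–H borylation finds that position; electrophilic hydroxylation would go ortho to a methoxy group instead. One pot is required.

**9 ⇒ 8 ⇒ 7.** The C8–vinyl bond is cut to bromide 8 (Suzuki–Miyaura coupling), and C8–Br to the flavan 7. Bromination is chosen over formylation–olefination because its C8 preference in 5,7-dialkoxyflavans is the better established. The coupling must tolerate a di-ortho-substituted, electron-rich bromide.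

**7 ⇒ 5 (through 6) ⇒ 4.** Ring C is opened at C4–C4a: an aryllithium 6 at the future C4a alkylated by a primary iodide. Acid-mediated Friedel–Crafts closure would ionise the benzylic ether; the anionic closure leaves C2 untouched. Chloride 4 is exchanged to iodide 5 so the ring can close at low temperature.

**4 ⇒ 2 + 3; 2 ⇒ 1.** O1–C2 is cut to iodophenol 2 and commercial (R)-3-chloro-1-phenylpropan-1-ol 3, joined with inversion. The stereocenter is bought, not made by asymmetric catalysis. Iodophenol 2 comes from 3,5-dimethoxyphenol 1 by ortho iodination, which marks the carbon that becomes C4a.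

## Roads not taken

**Alternative 1:** Ring A is cut last at C8–C8a, C6–C7 and C4a–C8a. Heating cyclobutenone A2 with the ring D enynyl methyl ether A3 starts a benzannulation cascade (Danheiser type) that should give phenol A1 with the stilbene and the C4–C2 chain in place.
- Merits: the hexasubstituted ring A is built with unambiguous regiochemistry, so the C6/C8 question of the chosen route never arises, and the stilbene is carried in and not made at a hindered position.
- Weak points: A2 (with its silylated (R)-carbinol chain) and A3 (an ynol ether conjugated to an electron-rich styrene) each need several steps and are sensitive. After A1, three more operations remain: selective carbinol desilylation, Mitsunobu closure at a hindered phenol with inversion, and phenol desilylation.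
- Comparison: this road is better in regiocontrol of ring A. The chosen plan is roughly half as long and starts from three commercial compounds.

**Alternative 2:** Ring C is cut at C3–C4 and O1–C2. A confined chiral imidodiphosphorimidate Brønsted acid dehydrates benzyl alcohol A5 to the ortho-quinone methide A6, which adds styrene A7 to give A4, the same compound as 8.
- Merits: ring C and the (S) centre are set in one catalytic step from achiral partners. If it performed, it would reach 8 in fewer steps than steps 1–5, and the endgame would be unchanged.
- Weak points: A6 is strongly stabilised by two methoxy groups and therefore a weak electrophile toward unactivated A7. The electron-rich ring of A5 can add to A6 (oligomerisation). The bromine next to the phenol oxygen sits where the catalyst must bind. A5 needs its own regioselective bromination.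
- Comparison: this road is better in step economy and uses catalytic asymmetry. The chosen plan buys the stereocenter and transfers it by a stereospecific substitution, and each of its front-end steps has close precedent.

**Alternative 3:** Ring C is cut at C4–C4a and C8a–O1. A Catellani reaction would alkylate the ortho C–H of aryl iodide A9 with iodo alcohol A10 and then close the ipso C–O bond, giving aldehyde A8. One olefination would then give 9.
- Merits: this is the shortest route to 9, and the C–O bond to the stereocenter is never broken, so no inversion step is needed.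
- Weak points: aryl–oxygen reductive elimination from a secondary benzylic alkoxide on palladium competes with β-hydride elimination to the ketone. Under carbonate base A10 can close to an oxetane. A9 carries an aldehyde beside the reacting carbon.
- Comparison: this road is better in step count if the termination works. The chosen plan uses only well-established individual steps to reach 9.

Key step: step 8

Assumption: the two Cα epimers of 13 are carried forward together, because step 9 converts both into the same alkene.

## Steps

Step 1
Reactants: 1 3,5-dimethoxyphenol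
Product: 2 2-iodo-3,5-dimethoxyphenol
Conditions: NIS (1.0 equiv), CH2Cl2, −40 to 0 °C, dark
Reagents that add atoms: N-iodosuccinimide, O=C1CCC(=O)N1I
Why: Electrophilic aromatic iodination; C2 is as activated as C4 but less hindered (C4 lies between two methoxy groups) and is statistically doubled, and one equivalent at low temperature limits 4-iodo and diiodo products.

Step 2
Reactants: 2 2-iodo-3,5-dimethoxyphenol; 3 (R)-3-chloro-1-phenylpropan-1-ol
Product: 4 1-[(1S)-3-chloro-1-phenylpropoxy]-2-iodo-3,5-dimethoxybenzene
Conditions: PPh3, DIAD, THF, 0 °C to rt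
Reagents that add atoms: none
Why: Mitsunobu reaction; the phenoxide of 2 displaces the alkoxyphosphonium of the (R)-carbinol by SN2 with inversion, which sets the later C2 as (S), and the primary chloride is inert.

Step 3
Reactants: 4 1-[(1S)-3-chloro-1-phenylpropoxy]-2-iodo-3,5-dimethoxybenzene
Product: 5 2-iodo-1-[(1S)-3-iodo-1-phenylpropoxy]-3,5-dimethoxybenzene
Conditions: NaI, 2-butanone, reflux
Reagents that add atoms: sodium iodide, [Na+].[I-]
Why: Finkelstein exchange at the primary carbon; the iodide lets the following ring closure run at low temperature, and the stereocenter is not involved.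

Step 4
Reactants: 5 2-iodo-1-[(1S)-3-iodo-1-phenylpropoxy]-3,5-dimethoxybenzene
Product: 7 (2S)-5,7-dimethoxy-2-phenyl-3,4-dihydro-2H-chromene ((S)-5,7-dimethoxyflavan), via aryllithium 6 (not isolated)
Conditions: n-BuLi (1.05 equiv), THF, −78 °C to rt
Reagents that add atoms: none
Why: Parham cyclisation; iodine–lithium exchange at the aryl iodide is far faster than at the alkyl iodide, and the 2,6-dialkoxyaryllithium 6 closes ring C by 6-exo-tet alkylation (C4–C4a) without touching C2.

Step 5
Reactants: 7 (2S)-5,7-dimethoxy-2-phenyl-3,4-dihydro-2H-chromene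
Product: 8 (2S)-8-bromo-5,7-dimethoxy-2-phenyl-3,4-dihydro-2H-chromene
Conditions: NBS (1.0 equiv), CH2Cl2, −78 to 0 °C
Reagents that add atoms: N-bromosuccinimide, O=C1CCC(=O)N1Br
Why: Electrophilic aromatic bromination; C8, ortho to the ring oxygen and to 7-OMe, is the more nucleophilic free position of 5,7-dialkoxyflavans (the site NBS attacks in protected catechins), and one equivalent avoids the 6,8-dibromide.

Step 6
Reactants: 8 (2S)-8-bromo-5,7-dimethoxy-2-phenyl-3,4-dihydro-2H-chromene
Product: 9 (2S)-8-ethenyl-5,7-dimethoxy-2-phenyl-3,4-dihydro-2H-chromene ((S)-5,7-dimethoxy-8-vinylflavan)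
Conditions: vinylboronic acid pinacol ester, Pd(OAc)2 (5 mol %), SPhos (10 mol %), K2CO3, dioxane/H2O, 85 °C; Et3N-washed silica
Reagents that add atoms: 4,4,5,5-tetramethyl-2-vinyl-1,3,2-dioxaborolane, C=CB1OC(C)(C)C(C)(C)O1
Why: Suzuki–Miyaura coupling; the dialkylbiarylphosphine is chosen for the di-ortho-substituted, electron-rich bromide, and the basic medium and base-washed silica protect the acid-sensitive trialkoxystyrene.

Step 7
Reactants: 10 2,6-dimethoxytoluene
Product: 12 3,5-dimethoxy-4-methylphenol, via arylboronate 11 (not isolated)
Conditions: [Ir(OMe)(cod)]2 (1.5 mol %), dtbpy (3 mol %), B2pin2 (0.6 equiv), THF, 80 °C; then KHSO5 (as Oxone, 2KHSO5·KHSO4·K2SO4), acetone/H2O, rt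
Reagents that add atoms: potassium peroxymonosulfate, [K+].[O-]S(=O)(=O)OO
Why: One-pot iridium-catalysed C–H borylation and oxidation; borylation is sterically controlled and C4 of 10 is the only C–H without an ortho substituent, and peroxymonosulfate converts the C–B bond of 11 into C–OH at the same carbon.

Step 8
Reactants: 9 (2S)-8-ethenyl-5,7-dimethoxy-2-phenyl-3,4-dihydro-2H-chromene; 12 3,5-dimethoxy-4-methylphenol
Product: 13 (2S)-8-[(2RS)-4,6-dimethoxy-5-methyl-2,3-dihydro-1-benzofuran-2-yl]-5,7-dimethoxy-2-phenyl-3,4-dihydro-2H-chromene (both Cα epimers)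
Conditions: undivided cell, graphite anode, Pt cathode, constant current (about 2 mA cm−2, 2.0–2.2 F mol−1 based on 9), n-Bu4NPF6 (0.1 M), 1,1,1,3,3,3-hexafluoropropan-2-ol/CH2Cl2 (1:4), 2,6-lutidine (1 equiv), 12 (3 equiv), 0 °C; stop at partial conversion, recover 9 and 12
Reagents that add atoms: none
Why: Two-electron anodic oxidation gives either the phenoxonium ion of 12 or the radical cation of 9; in both channels the ortho carbon of 12 bonds to the unhindered terminal Cβ, and the charge ends on Cα as a benzylic cation stabilised by O1 and 7-OMe (ortho) and 5-OMe (para). The phenol oxygen then closes the dihydrofuran by 5-exo-trig attack on that cation, and loss of the ortho proton rearomatises ring D. The closest known reaction type is the anodic or photocatalytic oxidative (3+2) annulation of electron-rich phenols with electron-rich styrenes to 2-aryl-2,3-dihydrobenzofurans; the difference here is a para-methyl phenol in place of a para-alkoxy phenol. Regiochemistry (carbon to Cβ, oxygen to Cα) is secured by the ring A stabilised cation. Site selectivity on 12 follows from its two equivalent ortho C–H positions and from the methyl group and two flanking methoxy groups that shield the para carbon. The new Cα stereocenter is not controlled, since C2 is too remote, and both epimers are accepted because step 9 removes it; C2 itself is off the reaction path. Selectivity against phenol homocoupling, styrene dimerisation, acid-induced hydroarylation and over-oxidation of 13 rests on excess 12, the lutidine buffer, low current density and limited charge.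

Step 9
Reactants: 13 (2S)-8-[(2RS)-4,6-dimethoxy-5-methyl-2,3-dihydro-1-benzofuran-2-yl]-5,7-dimethoxy-2-phenyl-3,4-dihydro-2H-chromene
Product: 15 2-[(E)-2-[(2S)-5,7-dimethoxy-2-phenyl-3,4-dihydro-2H-chromen-8-yl]ethenyl]-3,5-dimethoxy-4-methylphenol (the target), via trimethylsilyl ether 14 (not isolated)
Conditions: TMSOTf (1.5 equiv), 2,6-lutidine (3 equiv), CH2Cl2, −78 to 0 °C; then K2CO3, MeOH, rt; base-washed silica, exclusion of light
Reagents that add atoms: none
Why: Proposed new method: silylation of the dihydrofuran oxygen by TMSOTf should ionise the O2'–Cα bond because Cα carries the 2,4,6-trioxygenated ring A (a phenylogous acetal); the phenoxide leaves as its silyl ether 14 and cannot re-add, and 2,6-lutidine removes a Cβ proton from the conformer with rings A and D anti, giving the (E)-alkene by E1 elimination; the closest known reaction types are the silyl triflate–amine conversion of acetals into enol ethers and of epoxides into allylic silyl ethers, and the acid-induced opening of pterocarpans to isoflav-3-enes; K2CO3 in methanol then cleaves the aryl silyl ether without acid, and the plain benzylic O1–C2 bond, which lacks this stabilisation, should stay intact so that C2 remains (S).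

## Compound list

1 | 3,5-dimethoxyphenol | COc1cc(O)cc(OC)c1 | starting material
2 | 2-iodo-3,5-dimethoxyphenol | Oc1cc(OC)cc(OC)c1I | intermediate
3 | (R)-3-chloro-1-phenylpropan-1-ol | O[C@@H](c1ccccc1)CCCl | starting material
4 | 1-[(1S)-3-chloro-1-phenylpropoxy]-2-iodo-3,5-dimethoxybenzene | COc1cc(OC)c(I)c(O[C@H](c2ccccc2)CCCl)c1 | intermediate
5 | 2-iodo-1-[(1S)-3-iodo-1-phenylpropoxy]-3,5-dimethoxybenzene | COc1cc(OC)c(I)c(O[C@H](c2ccccc2)CCI)c1 | intermediate
6 | {2-[(1S)-3-iodo-1-phenylpropoxy]-4,6-dimethoxyphenyl}lithium | COc1cc(OC)c([Li])c(O[C@H](c2ccccc2)CCI)c1 | intermediate (not isolated)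
7 | (2S)-5,7-dimethoxy-2-phenyl-3,4-dihydro-2H-chromene | COc1cc(OC)c2c(c1)O[C@H](c1ccccc1)CC2 | intermediate
8 | (2S)-8-bromo-5,7-dimethoxy-2-phenyl-3,4-dihydro-2H-chromene | COc1cc(OC)c2c(c1Br)O[C@H](c1ccccc1)CC2 | intermediate
9 | (2S)-8-ethenyl-5,7-dimethoxy-2-phenyl-3,4-dihydro-2H-chromene | C=Cc1c(OC)cc(OC)c2c1O[C@H](c1ccccc1)CC2 | intermediate
10 | 2,6-dimethoxytoluene | Cc1c(OC)cccc1OC | starting material
11 | 2-(3,5-dimethoxy-4-methylphenyl)-4,4,5,5-tetramethyl-1,3,2-dioxaborolane | COc1cc(cc(OC)c1C)B1OC(C)(C)C(C)(C)O1 | intermediate (not isolated)
12 | 3,5-dimethoxy-4-methylphenol | COc1cc(O)cc(OC)c1C | intermediate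
13 | (2S)-8-[(2RS)-4,6-dimethoxy-5-methyl-2,3-dihydro-1-benzofuran-2-yl]-5,7-dimethoxy-2-phenyl-3,4-dihydro-2H-chromene | COc1cc2c(c(OC)c1C)CC(O2)c1c(OC)cc(OC)c2c1O[C@H](c1ccccc1)CC2 | intermediate
14 | trimethyl{2-[(E)-2-[(2S)-5,7-dimethoxy-2-phenyl-3,4-dihydro-2H-chromen-8-yl]ethenyl]-3,5-dimethoxy-4-methylphenoxy}silane | COc1cc(O[Si](C)(C)C)c(/C=C/c2c(OC)cc(OC)c3c2O[C@H](c2ccccc2)CC3)c(OC)c1C | intermediate (not isolated)
15 | 2-[(E)-2-[(2S)-5,7-dimethoxy-2-phenyl-3,4-dihydro-2H-chromen-8-yl]ethenyl]-3,5-dimethoxy-4-methylphenol | COc1cc(O)c(/C=C/c2c(OC)cc(OC)c3c2O[C@H](c2ccccc2)CC3)c(OC)c1C | target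

## Step count and least certain steps

Total steps: 9. Longest linear sequence: 8 (steps 1–6, 8, 9); step 7 is a one-step branch.

**Step 9 (bears the label).** The most likely failure is that ionisation is reversible or diverted. If the silyl group is lost before the proton, the phenol re-adds to Cα. Once some stilbene is present, its nucleophilic Cβ can add to another Cα cation (cationic dimerisation). Long exposure could begin to ionise O1–C2 and erode C2. The fallback uses known reactions, sets out from 13 and returns at 15. Lewis-acid thiolysis of the benzylic ether (PhSH, BF3·OEt2, CH2Cl2, −40 °C) should give the ring-opened sulfide phenol F1. Silylation (TBSCl, imidazole, DMF) gives the silyl ether F2. One equivalent of mCPBA at −78 °C gives the sulfoxide F3. Thermal syn-elimination of benzenesulfenic acid (toluene, NaHCO3, 90 °C) then gives the silyl-protected (E)-stilbene F4, and buffered fluoride (TBAF, AcOH, THF) releases 15.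

**Step 8 (key step).** Several processes can go wrong:
- electron transfer may favour a channel in which the phenol oxygen, not its ortho carbon, bonds to Cβ, leading to the 3-aryl regioisomer;
- the phenol may homocouple or be oxidised at its para-methyl group through a quinone methide;
- acid formed at the anode may protonate the trialkoxystyrene and start hydroarylation or oligomerisation;
- the product, as electron-rich as the reactants, may be oxidised further.

The fallback abandons the annulation and makes the alkene directly, setting out from 12 and 9 and returning at 15. Iodination of 12 (NIS, CH2Cl2) gives 2-iodo-3,5-dimethoxy-4-methylphenol F5. Acetylation (Ac2O, pyridine) gives the aryl acetate F6. Mizoroki–Heck coupling with 9 (Pd(OAc)2, n-Bu4NBr, NaHCO3, DMF, 90–100 °C) gives the stilbene acetate F7, and K2CO3 in methanol gives 15. The price is a coupling that must form a tetra-ortho-substituted stilbene, which is why it is not the first choice.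

**Step 4.** The aryllithium may abstract the benzylic C2 proton before it alkylates (anion translocation), which would scramble configuration or start a Wittig-type rearrangement. Exchange at the alkyl iodide and intermolecular butylation are further drains. The fallback closes O1–C2 last instead of C4–C4a, setting out from 2 and returning at 7. Heck coupling of 2 with 1-phenylprop-2-en-1-ol under ligand-free conditions (Pd(OAc)2, n-Bu4NCl, NaHCO3, DMF) gives, after enol–ketone isomerisation, 3-(2-hydroxy-4,6-dimethoxyphenyl)-1-phenylpropan-1-one F8. Asymmetric transfer hydrogenation (RuCl(p-cymene)[(R,R)-TsDPEN], HCO2H/Et3N) gives the (R)-carbinol F9. Intramolecular Mitsunobu reaction (PPh3, DIAD) closes ring C with inversion to 7.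

**Step 1.** Iodination may occur at C4 or twice, because all three free positions are strongly activated. The fallback replaces electrophilic substitution by directed ortho-metalation, setting out from 1 and returning at 2. Carbamoylation (ClCONEt2, K2CO3, MeCN) gives 3,5-dimethoxyphenyl diethylcarbamate F10. Lithiation ortho to the carbamate (s-BuLi, TMEDA, THF, −78 °C) and iodine quench give the 2-iodo carbamate F11. Hydrolysis (NaOH, EtOH, reflux) gives 2.

## Further compounds

F1 | step 9 | 2-{2-[(2S)-5,7-dimethoxy-2-phenyl-3,4-dihydro-2H-chromen-8-yl]-2-(phenylsulfanyl)ethyl}-3,5-dimethoxy-4-methylphenol (both Cα epimers) | COc1cc(O)c(CC(Sc2ccccc2)c2c(OC)cc(OC)c3c2O[C@H](c2ccccc2)CC3)c(OC)c1C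
F2 | step 9 | tert-butyldimethylsilyl ether of F1 | COc1cc(O[Si](C)(C)C(C)(C)C)c(CC(Sc2ccccc2)c2c(OC)cc(OC)c3c2O[C@H](c2ccccc2)CC3)c(OC)c1C
F3 | step 9 | phenyl sulfoxide of F2 | COc1cc(O[Si](C)(C)C(C)(C)C)c(CC(S(=O)c2ccccc2)c2c(OC)cc(OC)c3c2O[C@H](c2ccccc2)CC3)c(OC)c1C
F4 | step 9 | tert-butyl{2-[(E)-2-[(2S)-5,7-dimethoxy-2-phenyl-3,4-dihydro-2H-chromen-8-yl]ethenyl]-3,5-dimethoxy-4-methylphenoxy}dimethylsilane | COc1cc(O[Si](C)(C)C(C)(C)C)c(/C=C/c2c(OC)cc(OC)c3c2O[C@H](c2ccccc2)CC3)c(OC)c1C
F5 | step 8 | 2-iodo-3,5-dimethoxy-4-methylphenol | COc1cc(O)c(I)c(OC)c1C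
F6 | step 8 | 2-iodo-3,5-dimethoxy-4-methylphenyl acetate | COc1cc(OC(C)=O)c(I)c(OC)c1C
F7 | step 8 | 2-[(E)-2-[(2S)-5,7-dimethoxy-2-phenyl-3,4-dihydro-2H-chromen-8-yl]ethenyl]-3,5-dimethoxy-4-methylphenyl acetate | COc1cc(OC(C)=O)c(/C=C/c2c(OC)cc(OC)c3c2O[C@H](c2ccccc2)CC3)c(OC)c1C
F8 | step 4 | 3-(2-hydroxy-4,6-dimethoxyphenyl)-1-phenylpropan-1-one | COc1cc(O)c(CCC(=O)c2ccccc2)c(OC)c1
F9 | step 4 | (1R)-3-(2-hydroxy-4,6-dimethoxyphenyl)-1-phenylpropan-1-ol | COc1cc(O)c(CC[C@@H](O)c2ccccc2)c(OC)c1
F10 | step 1 | 3,5-dimethoxyphenyl N,N-diethylcarbamate | CCN(CC)C(=O)Oc1cc(OC)cc(OC)c1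
F11 | step 1 | 2-iodo-3,5-dimethoxyphenyl N,N-diethylcarbamate | CCN(CC)C(=O)Oc1cc(OC)cc(OC)c1I
A1 | alternative 1 | open-chain C8a phenol with both silyl ethers, (R)-carbinol | COc1cc(O[Si](C)(C)C(C)(C)C)c(/C=C/c2c(OC)cc(OC)c(CC[C@@H](O[Si](C)(C)C(C)(C)C)c3ccccc3)c2O)c(OC)c1C
A2 | alternative 1 | 4-[(3R)-3-(tert-butyldimethylsilyloxy)-3-phenylpropyl]-3-methoxycyclobut-2-en-1-one | COC1=CC(=O)C1CC[C@@H](O[Si](C)(C)C(C)(C)C)c1ccccc1
A3 | alternative 1 | tert-butyl{3,5-dimethoxy-2-[(E)-4-methoxybut-1-en-3-yn-1-yl]-4-methylphenoxy}dimethylsilane | COC#C/C=C/c1c(O[Si](C)(C)C(C)(C)C)cc(OC)c(C)c1OC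
A4 | alternative 2 | (2S)-8-bromo-5,7-dimethoxy-2-phenyl-3,4-dihydro-2H-chromene (same compound as 8) | COc1cc(OC)c2c(c1Br)O[C@H](c1ccccc1)CC2
A5 | alternative 2 | 3-bromo-2-hydroxy-4,6-dimethoxybenzyl alcohol | OCc1c(OC)cc(OC)c(Br)c1O
A6 | alternative 2 | 2-bromo-3,5-dimethoxy-6-methylidenecyclohexa-2,4-dien-1-one (ortho-quinone methide) | C=C1C(OC)=CC(OC)=C(Br)C1=O
A7 | alternative 2 | styrene | C=Cc1ccccc1
A8 | alternative 3 | (2S)-5,7-dimethoxy-2-phenyl-3,4-dihydro-2H-chromene-8-carbaldehyde | O=Cc1c(OC)cc(OC)c2c1O[C@H](c1ccccc1)CC2
A9 | alternative 3 | 2-iodo-4,6-dimethoxybenzaldehyde | O=Cc1c(I)cc(OC)cc1OC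
A10 | alternative 3 | (S)-3-iodo-1-phenylpropan-1-ol | O[C@H](c1ccccc1)CCI
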